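**Retrosynthetic overview**

- The target is a (2S)-flavanone whose ring A (C4a, C5, C6, C7, C8, C8a) is a fully substituted phloroglucinol: oxygens on C5, C7 and C8a (O1), the acyl carbon on C4a and two different hydroxybenzyl arms on C6 and C8. The plan rests on telling the C5 oxygen from the C8a oxygen, since this alone decides which arm is at C6 and which at C8.
- Ring A is therefore built de novo by a Danheiser benzannulation that forms C7–C8 and C4a–C8a. A 3-ethoxy-4-(arylmethyl)cyclobutenone supplies C4a-H, C5-OEt, C6 with its arm and C7; a 1-siloxy-3-arylpropyne supplies C8 with its arm and C8a-OSi. The product has C7-OH free, C8a-O silylated and C5-O ethylated.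
- Ring C follows: the C8a oxygen alone is unmasked and alkylated with inversion by an (R)-β-hydroxy Weinreb amide (O1–C2, sets 2S); C4a is brominated and a Parham cyclisation forms C4–C4a. BCl3 then removes the MOM groups and the peri O-ethyl group.
- The cyclobutenone comes from ethoxyacetylene and the ketene of a 3-arylpropanoic acid, assembled from 2,2'-methylenediphenol and 5-bromosalicylaldehyde (ortho-formylation, benzylic Suzuki coupling, Doebner condensation, hydrogenation). The siloxyalkyne comes from methyl (2-hydroxyphenyl)acetate by Kowalski homologation and O-silylation.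
- Ring order: the four arm benzene rings are bought; ring A is formed in step 13, ring C in step 19.

Key step: step 13

Remark: flavanone numbering (O1, C2, C3, C4, C4a, C5, C6, C7, C8, C8a) is used for these atoms at every stage.
Remark: in names, arm 8 = 2-(methoxymethoxy)benzyl and arm 6 = 2-(methoxymethoxy)-5-{2-(methoxymethoxy)-3-[2-(methoxymethoxy)benzyl]benzyl}benzyl; both include the benzylic CH2.
Remark: ethyl (R)-3-hydroxy-3-phenylpropanoate is assumed to be available enantiopure; the cyclobutenone is used as the racemate because its sp3 centre is erased in the key step.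

**Route**

Step 1
Reactants: 1 methyl (2-hydroxyphenyl)acetate
Product: 2 methyl [2-(methoxymethoxy)phenyl]acetate
Conditions: MOMCl, i-Pr2NEt, CH2Cl2, 0 °C → rt
Reagents that add atoms: chloromethyl methyl ether (MOMCl), COCCl
Why: O-alkylation of the phenol to its methoxymethyl acetal (MOM protection) under a hindered amine base should be faster than lactonisation and leaves the methyl ester untouched.

Step 2
Reactants: 2 methyl [2-(methoxymethoxy)phenyl]acetate
Product: 5 triisopropyl({3-[2-(methoxymethoxy)phenyl]prop-1-yn-1-yl}oxy)silane, via dibromo enolate 3 (not isolated), via lithium ynolate 4 (not isolated)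
Conditions: CH2Br2, LiTMP (lithium 2,2,6,6-tetramethylpiperidide, 2.1 equiv), THF, −78 °C; n-BuLi, −78 → 0 °C; TIPSCl, −78 °C → rt
Reagents that add atoms: dibromomethane, BrCBr; chlorotriisopropylsilane (TIPSCl), CC(C)[Si](Cl)(C(C)C)C(C)C
Why: Kowalski ester homologation, in which LiCHBr2 adds to the ester, the derived dibromomethyl ketone enolate 3 undergoes bromine–lithium exchange and a carbenoid 1,2-shift of the benzyl group to ynolate 4, and the bulky silyl chloride captures 4 on oxygen.

Step 3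
Reactants: 6 2,2'-methylenediphenol
Product: 7 2-hydroxy-3-(2-hydroxybenzyl)benzaldehyde
Conditions: MgCl2 (1.0 equiv), Et3N, (CH2O)n (2.2 equiv), MeCN, reflux
Reagents that add atoms: paraformaldehyde (as formaldehyde), C=O
Why: magnesium-mediated ortho-formylation of a phenol (Casnati–Skattebøl) is specific for the free ortho carbon, and with one equivalent of MgCl2 and limiting paraformaldehyde it should stop mainly at the mono-aldehyde because the first salicylaldehyde unit ties up the magnesium as a chelate, unchanged 6 being recycled.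

Step 4
Reactants: 7 2-hydroxy-3-(2-hydroxybenzyl)benzaldehyde
Product: 8 2-(methoxymethoxy)-3-[2-(methoxymethoxy)benzyl]benzaldehyde
Conditions: MOMCl (3 equiv), i-Pr2NEt, CH2Cl2, 0 °C → reflux
Reagents that add atoms: chloromethyl methyl ether (MOMCl), COCCl
Why: double MOM protection of the two phenols by O-alkylation, with excess reagent and gentle heating to overcome the hydrogen-bonded salicylaldehyde hydroxyl.

Step 5
Reactants: 8 2-(methoxymethoxy)-3-[2-(methoxymethoxy)benzyl]benzaldehyde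
Product: 9 {2-(methoxymethoxy)-3-[2-(methoxymethoxy)benzyl]phenyl}methanol
Conditions: NaBH4, MeOH/THF, 0 °C
Reagents that add atoms: none
Why: hydride reduction of the aryl aldehyde to the benzylic alcohol, to which the acetals are inert.

Step 6
Reactants: 9 {2-(methoxymethoxy)-3-[2-(methoxymethoxy)benzyl]phenyl}methanol
Product: 10 1-(chloromethyl)-2-(methoxymethoxy)-3-[2-(methoxymethoxy)benzyl]benzene
Conditions: PPh3, NCS, THF, 0 °C → rt
Reagents that add atoms: N-chlorosuccinimide (NCS), O=C1CCC(=O)N1Cl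
Why: Appel-type chlorination through the alkoxyphosphonium chloride is acid-free, so the MOM groups survive; the chloride is used at once.

Step 7
Reactants: 11 5-bromo-2-hydroxybenzaldehyde
Product: 12 5-bromo-2-(methoxymethoxy)benzaldehyde
Conditions: MOMCl, i-Pr2NEt, CH2Cl2, 0 °C → rt
Reagents that add atoms: chloromethyl methyl ether (MOMCl), COCCl
Why: MOM protection of the phenol by O-alkylation.

Step 8
Reactants: 12 5-bromo-2-(methoxymethoxy)benzaldehyde
Product: 13 2-(methoxymethoxy)-5-(4,4,5,5-tetramethyl-1,3,2-dioxaborolan-2-yl)benzaldehyde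
Conditions: B2pin2, Pd(dppf)Cl2 (cat.), KOAc, 1,4-dioxane, 85 °C
Reagents that add atoms: bis(pinacolato)diboron, CC1(C)OB(OC1(C)C)B1OC(C)(C)C(C)(C)O1
Why: Miyaura borylation of the aryl bromide tolerates the aldehyde and the acetal and places boron para to the protected phenol oxygen.

Step 9
Reactants: 10 1-(chloromethyl)-2-(methoxymethoxy)-3-[2-(methoxymethoxy)benzyl]benzene; 13 2-(methoxymethoxy)-5-(4,4,5,5-tetramethyl-1,3,2-dioxaborolan-2-yl)benzaldehyde
Product: 14 2-(methoxymethoxy)-5-{2-(methoxymethoxy)-3-[2-(methoxymethoxy)benzyl]benzyl}benzaldehyde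
Conditions: Pd(dppf)Cl2 (cat.), K3PO4, THF/H2O, 70 °C
Reagents that add atoms: none
Why: Suzuki–Miyaura coupling of a benzylic chloride with an arylboronate forms the second diarylmethane link at a defined position (para to the oxygen of the salicylaldehyde ring) without touching the aldehyde.

Step 10
Reactants: 14 2-(methoxymethoxy)-5-{2-(methoxymethoxy)-3-[2-(methoxymethoxy)benzyl]benzyl}benzaldehyde
Product: 15 (E)-3-(2-(methoxymethoxy)-5-{2-(methoxymethoxy)-3-[2-(methoxymethoxy)benzyl]benzyl}phenyl)prop-2-enoic acid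
Conditions: malonic acid, pyridine, piperidine (cat.), 90 °C; cold citric acid work-up
Reagents that add atoms: malonic acid, OC(=O)CC(O)=O
Why: Knoevenagel–Doebner condensation with decarboxylation gives the (E)-cinnamic acid directly under basic conditions that the MOM groups tolerate.

Step 11
Reactants: 15 (E)-cinnamic acid of step 10
Product: 16 2-(arm 6)acetic acid, i.e. 3-(2-(methoxymethoxy)-5-{2-(methoxymethoxy)-3-[2-(methoxymethoxy)benzyl]benzyl}phenyl)propanoic acid
Conditions: H2 (1 atm), 10% Pd/C, EtOAc, rt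
Reagents that add atoms: none
Why: catalytic hydrogenation saturates the conjugated alkene only; there is no hydrogenolysable group in the molecule.

Step 12
Reactants: 16 2-(arm 6)acetic acid; 17 ethoxyacetylene
Product: 20 rac-3-ethoxy-4-(arm 6)cyclobut-2-en-1-one, via acid chloride 18 (not isolated), via ketene 19 (not isolated)
Conditions: Me2C=C(Cl)NMe2 (1.0 equiv), CH2Cl2, 0 °C → rt; then slow addition to 17 (3 equiv), Et3N, Et2O, rt
Reagents that add atoms: none
Why: the α-chloroenamine makes acid chloride 18 without free HCl so the MOM acetals survive, Et3N dehydrochlorinates it to aldoketene 19, and a ketene–ynol ether [2+2] cycloaddition (the terminal alkyne carbon bonds to the ketene carbonyl carbon) should give the 3-ethoxy-4-substituted cyclobutenone as the racemate, slow addition and excess alkyne holding back ketene dimerisation.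

Step 13
Reactants: 20 rac-3-ethoxy-4-(arm 6)cyclobut-2-en-1-one; 5 triisopropyl({3-[2-(methoxymethoxy)phenyl]prop-1-yn-1-yl}oxy)silane
Product: 25 6-(arm 6)-5-ethoxy-2-(arm 8)-3-(triisopropylsilyloxy)phenol, via vinylketene 21 (not isolated), via alkenylcyclobutenone 22 (not isolated), via dienylketene 23 (not isolated), via cyclohexadienone 24 (not isolated)
Conditions: 5 (1.5 equiv), toluene, 80 → 110 °C, sealed tube, argon
Reagents that add atoms: none
Why: Danheiser benzannulation: 4π-electrocyclic opening of 20, with the C6 arm rotating outward, gives vinylketene 21, whose ketene C=C undergoes a [2+2] cycloaddition with 5 to form C7–C8 and C4a–C8a in the 4-alkenyl-3-siloxycyclobutenone 22. A second 4π opening gives dienylketene 23, and ring A closes by a thermal disrotatory 6π-electrocyclisation (six-membered carbocycle, re-forming C6–C7) to cyclohexa-2,4-dienone 24, which tautomerises to phenol 25. The closest known reaction is the benzannulation of 3-substituted cyclobutenones with triisopropylsiloxyalkynes to resorcinol monosilyl ethers. No stereocentre is created, since the sp3 carbon C6 of 20, 22 and 24 becomes aromatic. The step needs regioselectivity in the ketene–ynol ether [2+2], and the polarisation of 5 secures it: its benzyl-bearing carbon is the nucleophile and attacks the ketene carbonyl carbon C7, leaving the siloxy carbon to bond to C4a, so C5-OEt, C8a-OTIPS, free C7-OH and C4a-H follow from connectivity alone; the excess of 5 should keep 21 from acylating the hindered product phenol.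

Step 14
Reactants: 25 6-(arm 6)-5-ethoxy-2-(arm 8)-3-(triisopropylsilyloxy)phenol
Product: 26 [4-(arm 6)-5-ethoxy-3-(methoxymethoxy)-2-(arm 8)phenoxy]triisopropylsilane
Conditions: NaH, MOMCl, THF/DMF, 0 °C
Reagents that add atoms: chloromethyl methyl ether (MOMCl), COCCl
Why: O-alkylation of the sodium phenoxide (MOM protection) caps the doubly ortho-substituted C7 oxygen, and the meta-placed aryl silyl ether cannot migrate.

Step 15
Reactants: 26 silyl ether of step 14
Product: 27 4-(arm 6)-5-ethoxy-3-(methoxymethoxy)-2-(arm 8)phenol (free C8a-OH)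
Conditions: Bu4NF, AcOH, THF, 0 °C
Reagents that add atoms: none
Why: buffered fluoride desilylation cleaves only the aryl O–Si bond, so the C8a oxygen is the single free phenol.

Step 16
Reactants: 28 ethyl (R)-3-hydroxy-3-phenylpropanoate
Product: 29 (R)-3-hydroxy-N-methoxy-N-methyl-3-phenylpropanamide
Conditions: MeNHOMe·HCl, i-PrMgCl, THF, −20 → 0 °C
Reagents that add atoms: N,O-dimethylhydroxylamine hydrochloride, CNOC.Cl
Why: aminolysis of the ester by the chloromagnesium amide gives the Weinreb amide, and the carbinol centre is not involved and stays (R).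

Step 17
Reactants: 27 phenol with free C8a-OH; 29 (R)-3-hydroxy-N-methoxy-N-methyl-3-phenylpropanamide
Product: 30 (3S)-3-[4-(arm 6)-5-ethoxy-3-(methoxymethoxy)-2-(arm 8)phenoxy]-N-methoxy-N-methyl-3-phenylpropanamide
Conditions: PPh3, DIAD, toluene, 0 °C → rt
Reagents that add atoms: none
Why: Mitsunobu etherification, in which SN2 displacement of the alkoxyphosphonium by the C8a phenoxide inverts the (R)-carbinol and so sets the future C2 as (S) while forming O1–C2.

Step 18
Reactants: 30 aryl ether of step 17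
Product: 31 (3S)-3-[6-bromo-4-(arm 6)-5-ethoxy-3-(methoxymethoxy)-2-(arm 8)phenoxy]-N-methoxy-N-methyl-3-phenylpropanamide (Br on C4a)
Conditions: NBS (1.0 equiv), CH2Cl2, −40 → 0 °C, dark
Reagents that add atoms: N-bromosuccinimide (NBS), O=C1CCC(=O)N1Br
Why: electrophilic aromatic bromination goes to C4a, the only free position of ring A, which is ortho to the C5 and C8a oxygens and para to the C7 oxygen and so far more activated than any position of the mono-oxygenated arm rings.

Step 19
Reactants: 31 aryl bromide of step 18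
Product: 34 (2S)-6-(arm 6)-5-ethoxy-7-(methoxymethoxy)-8-(arm 8)-2-phenylchroman-4-one, via aryllithium 32 (not isolated), via tetrahedral adduct 33 (not isolated)
Conditions: t-BuLi (2.1 equiv), THF, −78 °C; AcOH, −78 °C → rt
Reagents that add atoms: none
Why: Parham cyclisation, in which bromine–lithium exchange at C4a is followed by 6-exo attack on the Weinreb amide to the chelated adduct 33 (C4–C4a, ring C), and the cold acidic quench releases the ketone without base so that C2 is not opened by retro-oxa-Michael reaction and stays (S).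

Step 20
Reactants: 34 protected flavanone
Product: 35 (2S)-5,7-dihydroxy-8-(2-hydroxybenzyl)-6-{2-hydroxy-5-[2-hydroxy-3-(2-hydroxybenzyl)benzyl]benzyl}-2-phenylchroman-4-one (target)
Conditions: BCl3 (excess), CH2Cl2, −78 → 0 °C; then H2O
Reagents that add atoms: none
Why: Lewis-acid dealkylation, in which BCl3 cleaves the five MOM acetals and, through the six-membered chelate between the C4 carbonyl and the C5 oxygen, the peri ethyl ether, while O1 is a weakly basic vinylogous ester oxygen so the C2–O1 bond and the (S) centre should be preserved.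

**Compound list**

1 | methyl (2-hydroxyphenyl)acetate | COC(=O)Cc1ccccc1O | starting material
2 | methyl [2-(methoxymethoxy)phenyl]acetate | COCOc1ccccc1CC(=O)OC | intermediate
3 | lithium 1,1-dibromo-3-[2-(methoxymethoxy)phenyl]prop-1-en-2-olate | [Li+].[O-]C(Cc1ccccc1OCOC)=C(Br)Br | intermediate
4 | lithium 3-[2-(methoxymethoxy)phenyl]prop-1-yn-1-olate | [Li+].[O-]C#CCc1ccccc1OCOC | intermediate
5 | triisopropyl({3-[2-(methoxymethoxy)phenyl]prop-1-yn-1-yl}oxy)silane | COCOc1ccccc1CC#CO[Si](C(C)C)(C(C)C)C(C)C | intermediate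
6 | 2,2'-methylenediphenol | Oc1ccccc1Cc1ccccc1O | starting material
7 | 2-hydroxy-3-(2-hydroxybenzyl)benzaldehyde | O=Cc1cccc(Cc2ccccc2O)c1O | intermediate
8 | 2-(methoxymethoxy)-3-[2-(methoxymethoxy)benzyl]benzaldehyde | COCOc1ccccc1Cc1cccc(C=O)c1OCOC | intermediate
9 | {2-(methoxymethoxy)-3-[2-(methoxymethoxy)benzyl]phenyl}methanol | COCOc1ccccc1Cc1cccc(CO)c1OCOC | intermediate
10 | 1-(chloromethyl)-2-(methoxymethoxy)-3-[2-(methoxymethoxy)benzyl]benzene | COCOc1ccccc1Cc1cccc(CCl)c1OCOC | intermediate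
11 | 5-bromo-2-hydroxybenzaldehyde | O=Cc1cc(Br)ccc1O | starting material
12 | 5-bromo-2-(methoxymethoxy)benzaldehyde | COCOc1ccc(Br)cc1C=O | intermediate
13 | 2-(methoxymethoxy)-5-(4,4,5,5-tetramethyl-1,3,2-dioxaborolan-2-yl)benzaldehyde | COCOc1ccc(cc1C=O)B1OC(C)(C)C(C)(C)O1 | intermediate
14 | 2-(methoxymethoxy)-5-{2-(methoxymethoxy)-3-[2-(methoxymethoxy)benzyl]benzyl}benzaldehyde | COCOc1ccccc1Cc1cccc(Cc2ccc(OCOC)c(C=O)c2)c1OCOC | intermediate
15 | (E)-3-(2-(methoxymethoxy)-5-{2-(methoxymethoxy)-3-[2-(methoxymethoxy)benzyl]benzyl}phenyl)prop-2-enoic acid | COCOc1ccccc1Cc1cccc(Cc2ccc(OCOC)c(/C=C/C(O)=O)c2)c1OCOC | intermediate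
16 | 2-(arm 6)acetic acid = 3-(2-(methoxymethoxy)-5-{2-(methoxymethoxy)-3-[2-(methoxymethoxy)benzyl]benzyl}phenyl)propanoic acid | COCOc1ccccc1Cc1cccc(Cc2ccc(OCOC)c(CCC(O)=O)c2)c1OCOC | intermediate
17 | ethoxyacetylene | CCOC#C | starting material
18 | 2-(arm 6)acetyl chloride | COCOc1ccccc1Cc1cccc(Cc2ccc(OCOC)c(CCC(Cl)=O)c2)c1OCOC | intermediate
19 | 2-(arm 6)ethen-1-one (aldoketene) | COCOc1ccccc1Cc1cccc(Cc2ccc(OCOC)c(CC=C=O)c2)c1OCOC | intermediate
20 | rac-3-ethoxy-4-(arm 6)cyclobut-2-en-1-one | CCOC1=CC(=O)C1Cc1cc(Cc2cccc(Cc3ccccc3OCOC)c2OCOC)ccc1OCOC | intermediate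
21 | (3Z)-3-ethoxy-4-(arm 6)buta-1,3-dien-1-one | O=C=C/C(OCC)=C/Cc1cc(Cc2cccc(Cc3ccccc3OCOC)c2OCOC)ccc1OCOC | intermediate
22 | rac-4-[(Z)-1-ethoxy-2-(arm 6)ethenyl]-2-(arm 8)-3-(triisopropylsilyloxy)cyclobut-2-en-1-one | O=C1C(Cc2ccccc2OCOC)=C(O[Si](C(C)C)(C(C)C)C(C)C)C1/C(OCC)=C/Cc1cc(Cc2cccc(Cc3ccccc3OCOC)c2OCOC)ccc1OCOC | intermediate
23 | (3E,5Z)-5-ethoxy-6-(arm 6)-2-(arm 8)-3-(triisopropylsilyloxy)hexa-1,3,5-trien-1-one | O=C=C(Cc1ccccc1OCOC)/C(O[Si](C(C)C)(C(C)C)C(C)C)=C\C(OCC)=C\Cc1cc(Cc2cccc(Cc3ccccc3OCOC)c2OCOC)ccc1OCOC | intermediate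
24 | rac-6-(arm 6)-5-ethoxy-2-(arm 8)-3-(triisopropylsilyloxy)cyclohexa-2,4-dien-1-one | O=C1C(Cc2ccccc2OCOC)=C(O[Si](C(C)C)(C(C)C)C(C)C)C=C(OCC)C1Cc1cc(Cc2cccc(Cc3ccccc3OCOC)c2OCOC)ccc1OCOC | intermediate
25 | 6-(arm 6)-5-ethoxy-2-(arm 8)-3-(triisopropylsilyloxy)phenol | Oc1c(Cc2ccccc2OCOC)c(O[Si](C(C)C)(C(C)C)C(C)C)cc(OCC)c1Cc1cc(Cc2cccc(Cc3ccccc3OCOC)c2OCOC)ccc1OCOC | intermediate
26 | [4-(arm 6)-5-ethoxy-3-(methoxymethoxy)-2-(arm 8)phenoxy]triisopropylsilane | COCOc1c(Cc2ccccc2OCOC)c(O[Si](C(C)C)(C(C)C)C(C)C)cc(OCC)c1Cc1cc(Cc2cccc(Cc3ccccc3OCOC)c2OCOC)ccc1OCOC | intermediate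
27 | 4-(arm 6)-5-ethoxy-3-(methoxymethoxy)-2-(arm 8)phenol | COCOc1c(Cc2ccccc2OCOC)c(O)cc(OCC)c1Cc1cc(Cc2cccc(Cc3ccccc3OCOC)c2OCOC)ccc1OCOC | intermediate
28 | ethyl (R)-3-hydroxy-3-phenylpropanoate | CCOC(=O)C[C@@H](O)c1ccccc1 | starting material
29 | (R)-3-hydroxy-N-methoxy-N-methyl-3-phenylpropanamide | CON(C)C(=O)C[C@@H](O)c1ccccc1 | intermediate
30 | (3S)-3-[4-(arm 6)-5-ethoxy-3-(methoxymethoxy)-2-(arm 8)phenoxy]-N-methoxy-N-methyl-3-phenylpropanamide | CON(C)C(=O)C[C@@H](c1ccccc1)Oc1cc(OCC)c(Cc2cc(Cc3cccc(Cc4ccccc4OCOC)c3OCOC)ccc2OCOC)c(OCOC)c1Cc1ccccc1OCOC | intermediate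
31 | (3S)-3-[6-bromo-4-(arm 6)-5-ethoxy-3-(methoxymethoxy)-2-(arm 8)phenoxy]-N-methoxy-N-methyl-3-phenylpropanamide | CON(C)C(=O)C[C@@H](c1ccccc1)Oc1c(Br)c(OCC)c(Cc2cc(Cc3cccc(Cc4ccccc4OCOC)c3OCOC)ccc2OCOC)c(OCOC)c1Cc1ccccc1OCOC | intermediate
32 | C4a-lithio derivative of 31 (lithium in place of bromine) | CON(C)C(=O)C[C@@H](c1ccccc1)Oc1c([Li])c(OCC)c(Cc2cc(Cc3cccc(Cc4ccccc4OCOC)c3OCOC)ccc2OCOC)c(OCOC)c1Cc1ccccc1OCOC | intermediate
33 | lithium (2S)-6-(arm 6)-5-ethoxy-4-[methoxy(methyl)amino]-7-(methoxymethoxy)-8-(arm 8)-2-phenylchroman-4-olate (C4 epimers) | CON(C)C1(O[Li])C[C@@H](c2ccccc2)Oc2c(Cc3ccccc3OCOC)c(OCOC)c(Cc3cc(Cc4cccc(Cc5ccccc5OCOC)c4OCOC)ccc3OCOC)c(OCC)c21 | intermediate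
34 | (2S)-6-(arm 6)-5-ethoxy-7-(methoxymethoxy)-8-(arm 8)-2-phenylchroman-4-one | O=C1C[C@@H](c2ccccc2)Oc2c(Cc3ccccc3OCOC)c(OCOC)c(Cc3cc(Cc4cccc(Cc5ccccc5OCOC)c4OCOC)ccc3OCOC)c(OCC)c21 | intermediate
35 | (2S)-5,7-dihydroxy-8-(2-hydroxybenzyl)-6-{2-hydroxy-5-[2-hydroxy-3-(2-hydroxybenzyl)benzyl]benzyl}-2-phenylchroman-4-one | O=C1C[C@@H](c2ccccc2)Oc2c(Cc3ccccc3O)c(O)c(Cc3cc(Cc4cccc(Cc5ccccc5O)c4O)ccc3O)c(O)c21 | target

**Step count and risks**

Total step count: 20. Longest linear sequence: 15 steps (steps 3, 4, 5, 6, 9, 10, 11, 12, 13, 14, 15, 17, 18, 19, 20).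

Steps most likely to fail:

1. Step 13 (benzannulation). The electrocyclic opening of the donor-stabilised cyclobutenone may need a temperature at which the siloxyalkyne is lost by 1,3-silyl shift to a silylketene, and the vinylketene may acylate the product phenol instead of adding to the alkyne. The fallback sets out from acid chloride 18 and comes back to the route at vinylketene 21; it makes the vinylketene at room temperature without any ring opening. Acid chloride 18 is added to LiCH2CO2Et (from EtOAc and LiN(i-Pr)2, THF, −78 °C) to give, by crossed Claisen acylation, ethyl 4-(arm 6)-3-oxobutanoate F1. Triethyl orthoformate with catalytic pyridinium tosylate in EtOH converts it into ethyl (E)-3-ethoxy-4-(arm 6)but-2-enoate F2. LiOH in THF/H2O gives (E)-3-ethoxy-4-(arm 6)but-2-enoic acid F3, and Me2C=C(Cl)NMe2 gives (E)-3-ethoxy-4-(arm 6)but-2-enoyl chloride F4. Et3N in CH2Cl2 at 0 °C → rt in the presence of 5 removes HCl across the four-carbon unit (γ-deprotonation) and gives 21, which 5 traps as 22; warming to 80 °C then carries 22 through 23 and 24 to 25. Each stage is known chemistry: vinylketenes by dehydrohalogenation of α,β-unsaturated acid chlorides, their [2+2] cycloaddition with siloxyalkynes, and the thermal rearrangement of 4-alkenylcyclobutenones to phenols.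

2. Step 17 (Mitsunobu etherification). The activated carbinol may eliminate to the cinnamoyl amide, since the C3 hydrogens are α to the amide carbonyl, and partial ionisation at the benzylic carbon would lower the enantiomeric purity at C2. The fallback sets out from 27 and comes back at 30; it uses a carbinol with no acidic neighbour. Commercial (R)-1-phenylpropane-1,3-diol is silylated at the primary hydroxyl (TBSCl, imidazole, CH2Cl2, 0 °C) to (R)-3-[(tert-butyldimethylsilyl)oxy]-1-phenylpropan-1-ol F5. Mitsunobu reaction of 27 with F5 (PPh3, DIAD, toluene, 0 °C) gives with inversion the (S)-ether, tert-butyl{(3S)-3-[4-(arm 6)-5-ethoxy-3-(methoxymethoxy)-2-(arm 8)phenoxy]-3-phenylpropoxy}dimethylsilane F6. Bu4NF gives the primary alcohol (3S)-3-[4-(arm 6)-5-ethoxy-3-(methoxymethoxy)-2-(arm 8)phenoxy]-3-phenylpropan-1-ol F7. TEMPO with PhI(OAc)2 in MeCN/H2O oxidises it to (3S)-3-[4-(arm 6)-5-ethoxy-3-(methoxymethoxy)-2-(arm 8)phenoxy]-3-phenylpropanoic acid F8. Coupling with MeNHOMe·HCl (EDC·HCl, HOBt, N-methylmorpholine) gives 30.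

3. Step 2 (siloxyalkyne). The arylacetic ester may be enolised by LiCHBr2 or the lithium amide instead of being attacked at the carbonyl, and the benzylic, propargylic ynolate may isomerise under the basic conditions. The fallback sets out from 2 and comes back at ynolate 4; it reaches the ynolate by oxidation of an acetylide instead of homologation of the ester. Reduction of 2 with i-Bu2AlH (CH2Cl2, −78 °C) gives [2-(methoxymethoxy)phenyl]acetaldehyde F9. Ohira–Bestmann alkynylation (dimethyl (1-diazo-2-oxopropyl)phosphonate, K2CO3, MeOH, 0 °C) gives 1-(methoxymethoxy)-2-(prop-2-yn-1-yl)benzene F10. Deprotonation with n-BuLi (THF, −78 °C) and oxidation of the lithium acetylide with t-BuOOLi (from t-BuOOH and LiN(SiMe3)2) gives 4, which is silylated on oxygen with TIPSOTf to 5.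

**Further compounds**

F1 | step 13 | ethyl 4-(arm 6)-3-oxobutanoate | CCOC(=O)CC(=O)CCc1cc(Cc2cccc(Cc3ccccc3OCOC)c2OCOC)ccc1OCOC
F2 | step 13 | ethyl (E)-3-ethoxy-4-(arm 6)but-2-enoate | CCOC(=O)/C=C(/OCC)CCc1cc(Cc2cccc(Cc3ccccc3OCOC)c2OCOC)ccc1OCOC
F3 | step 13 | (E)-3-ethoxy-4-(arm 6)but-2-enoic acid | OC(=O)/C=C(/OCC)CCc1cc(Cc2cccc(Cc3ccccc3OCOC)c2OCOC)ccc1OCOC
F4 | step 13 | (E)-3-ethoxy-4-(arm 6)but-2-enoyl chloride | ClC(=O)/C=C(/OCC)CCc1cc(Cc2cccc(Cc3ccccc3OCOC)c2OCOC)ccc1OCOC
F5 | step 17 | (R)-3-[(tert-butyldimethylsilyl)oxy]-1-phenylpropan-1-ol | CC(C)(C)[Si](C)(C)OCC[C@@H](O)c1ccccc1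
F6 | step 17 | tert-butyl{(3S)-3-[4-(arm 6)-5-ethoxy-3-(methoxymethoxy)-2-(arm 8)phenoxy]-3-phenylpropoxy}dimethylsilane | CC(C)(C)[Si](C)(C)OCC[C@@H](c1ccccc1)Oc1cc(OCC)c(Cc2cc(Cc3cccc(Cc4ccccc4OCOC)c3OCOC)ccc2OCOC)c(OCOC)c1Cc1ccccc1OCOC
F7 | step 17 | (3S)-3-[4-(arm 6)-5-ethoxy-3-(methoxymethoxy)-2-(arm 8)phenoxy]-3-phenylpropan-1-ol | OCC[C@@H](c1ccccc1)Oc1cc(OCC)c(Cc2cc(Cc3cccc(Cc4ccccc4OCOC)c3OCOC)ccc2OCOC)c(OCOC)c1Cc1ccccc1OCOC
F8 | step 17 | (3S)-3-[4-(arm 6)-5-ethoxy-3-(methoxymethoxy)-2-(arm 8)phenoxy]-3-phenylpropanoic acid | OC(=O)C[C@@H](c1ccccc1)Oc1cc(OCC)c(Cc2cc(Cc3cccc(Cc4ccccc4OCOC)c3OCOC)ccc2OCOC)c(OCOC)c1Cc1ccccc1OCOC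
F9 | step 2 | [2-(methoxymethoxy)phenyl]acetaldehyde | COCOc1ccccc1CC=O
F10 | step 2 | 1-(methoxymethoxy)-2-(prop-2-yn-1-yl)benzene | COCOc1ccccc1CC#C
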